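**Retrosynthetic overview**

1. Feature: in ring B the acetyl C=O and the ring C=O lying between the acetyl-bearing carbon and the carbon that carries the methylene bridge form a β-diketone. This unit is carried as C3/C5 of a 3-methylisoxazole whose C4 is the acetyl-bearing ring carbon, so the bridge-bearing ring carbon becomes the lateral carbon on isoxazole C5.
2. Key disconnection: the bond between that lateral carbon and the ring carbonyl next to the CMe2 carbon, made by an intramolecular Claisen condensation of the lateral anion onto a methyl ester. This closes ring B onto the preformed isoxazole.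
3. Precursor: the 4-acyl bond comes from an isoxazole-4-carbonyl chloride and the enolate of methyl isobutyrate. The CH2–CH2 link comes from lateral lithiation of ethyl 3,5-dimethylisoxazole-4-carboxylate, addition to the ring A aldehyde (trapped as a lactone) and ionic hydrogenolysis.
4. Ring A is bought as 2-methylphloroglucinol and elaborated first: C-butanoylation, 4-O-methylation, formylation, bis-benzylation.
5. Ring order: ring A (purchased), isoxazole (purchased), ring B (step 9). End game: hydrogenolysis of both benzyl ethers and the N–O bond, then hydrolysis of the enaminone.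

Key step: step 9

Remark (assumption): the target has no stereocentre and ring B is written as one tautomer of an enolised β-triketone. Compounds 9, 10 and 17 are racemic; their stereocentres are erased in step 6 and, for 17, by enolisation after step 10.

**Step 1**
Reactants: 1 2-methylphloroglucinol; 2 butanoyl chloride
Product: 3 1-(2,4,6-trihydroxy-3-methylphenyl)butan-1-one
Conditions: AlCl3 (3.5 equiv), PhNO2–CH2Cl2, 0 °C → 40 °C; ice/HCl
Reagents that add atoms: none
Why: Friedel–Crafts C-acylation of the strongly activated phloroglucinol ring, in which the two free positions of 1 are equivalent and the first acyl group deactivates the ring towards a second acylation.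

**Step 2**
Reactants: 3 1-(2,4,6-trihydroxy-3-methylphenyl)butan-1-one
Product: 4 1-(2,6-dihydroxy-4-methoxy-3-methylphenyl)butan-1-one (aspidinol)
Conditions: Me2SO4 (1.0 equiv), K2CO3 (1.0 equiv), acetone, rt
Reagents that add atoms: dimethyl sulfate, COS(=O)(=O)OC
Why: Williamson O-methylation with limiting reagent should select the 4-hydroxyl para to the ketone, the most acidic phenol and the one not engaged with the hydrogen-bonded acyl group, as is general for 2,4,6-trihydroxyaryl ketones; minor isomers would be removed by chromatography.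

**Step 3**
Reactants: 4 aspidinol
Product: 5 3-butanoyl-2,4-dihydroxy-6-methoxy-5-methylbenzaldehyde
Conditions: Cl2CHOMe (1.2 equiv), TiCl4 (2.5 equiv), CH2Cl2, −10 → 0 °C; then 1 M HCl
Reagents that add atoms: dichloromethyl methyl ether, COC(Cl)Cl; water, O
Why: Rieche formylation attacks the single unsubstituted ring carbon, which is ortho or para to all three oxygen donors, while the chelated aryl ketone is inert, and hydrolysis of the α-chloro ether on work-up releases the aldehyde.

**Step 4**
Reactants: 5 3-butanoyl-2,4-dihydroxy-6-methoxy-5-methylbenzaldehyde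
Product: 6 2,4-bis(benzyloxy)-3-butanoyl-6-methoxy-5-methylbenzaldehyde
Conditions: BnBr (3 equiv), K2CO3 (4 equiv), KI (cat.), DMF, 60 °C
Reagents that add atoms: benzyl bromide, BrCc1ccccc1
Why: Williamson etherification of both phenols, run warm in DMF with iodide catalysis because each is hydrogen-bonded to a carbonyl group, with O-alkylation as the productive path on the fully substituted ring.

**Step 5**
Reactants: 7 ethyl 3,5-dimethylisoxazole-4-carboxylate; 6 2,4-bis(benzyloxy)-3-butanoyl-6-methoxy-5-methylbenzaldehyde
Product: 10 (±)-6-[2,4-bis(benzyloxy)-3-butanoyl-6-methoxy-5-methylphenyl]-3-methyl-6,7-dihydro-4H-pyrano[3,4-d]isoxazol-4-one, via lithiated isoxazole ester 8 (not isolated), via lithium alkoxide adduct 9 (not isolated)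
Conditions: LDA (LiN(iPr)2, 1.05 equiv), THF, −78 °C; then 6, −78 °C → rt; 1 M HCl work-up
Reagents that add atoms: none
Why: Lateral metalation of the 5-methyl group, the only one conjugated through C5=C4 with the 4-ester, gives a vinylogous ester enolate that adds to the aldehyde in preference to the doubly flanked, twisted butanoyl ketone, and the alkoxide then closes onto the ethyl ester to the δ-lactone (as in the toluate-anion route to 3-aryl-dihydroisocoumarins), which makes the addition irreversible; the new stereocentre forms racemic and is removed in step 6.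

**Step 6**
Reactants: 10 the δ-lactone
Product: 11 5-[2-[2,4-bis(benzyloxy)-3-butanoyl-6-methoxy-5-methylphenyl]ethyl]-3-methylisoxazole-4-carboxylic acid
Conditions: Et3SiH (3 equiv), CF3CO2H (10 equiv), CH2Cl2, 0 °C; aqueous work-up
Reagents that add atoms: none
Why: Ionic hydrogenation, in which acid ionises the benzylic C–O bond of the lactone to a cation stabilised by the three ortho/para oxygen donors and Et3SiH delivers hydride, should release the carboxylic acid directly, while the twisted butanoyl ketone and the benzyl ethers react much more slowly at 0 °C.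

**Step 7**
Reactants: 11 the carboxylic acid
Product: 12 5-[2-[2,4-bis(benzyloxy)-3-butanoyl-6-methoxy-5-methylphenyl]ethyl]-3-methylisoxazole-4-carbonyl chloride (used crude)
Conditions: (COCl)2 (1.5 equiv), DMF (cat.), CH2Cl2, 0 °C → rt; evaporate
Reagents that add atoms: oxalyl chloride, O=C(Cl)C(=O)Cl
Why: DMF-catalysed conversion of a carboxylic acid into its chloride, to which the ketone, ethers and isoxazole are inert.

**Step 8**
Reactants: 12 the acid chloride; 13 methyl isobutyrate
Product: 15 methyl 3-[5-[2-[2,4-bis(benzyloxy)-3-butanoyl-6-methoxy-5-methylphenyl]ethyl]-3-methylisoxazol-4-yl]-2,2-dimethyl-3-oxopropanoate, via lithium enolate of methyl isobutyrate 14 (not isolated)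
Conditions: 13, LDA (1.05 equiv), THF, −78 °C; cannulate into 12, THF, −78 °C; AcOH quench at −78 °C
Reagents that add atoms: none
Why: Claisen-type C-acylation of a fully substituted lithium ester enolate by an acid chloride gives a β-keto ester with no proton between its carbonyls, so one equivalent of enolate suffices, and inverse addition at −78 °C keeps free enolate away from the butanoyl ketone and from the acidic lateral CH2 of the product.

**Step 9**
Reactants: 15 the β-keto ester
Product: 17 (±)-7-[[2,4-bis(benzyloxy)-3-butanoyl-6-methoxy-5-methylphenyl]methyl]-3,5,5-trimethyl-1,2-benzoxazole-4,6(5H,7H)-dione, via lateral lithio anion 16 (not isolated)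
Conditions: LDA (3.2 equiv), THF (0.02 M), −78 → −20 °C; then 1 M HCl
Reagents that add atoms: none
Why: LDA removes a proton from the CH2 on isoxazole C5 to give an anion delocalised through C5=C4 into the 4-acyl carbonyl, whose carbon terminus adds to the methyl ester on the quaternary carbon with loss of methoxide; this is an intramolecular Claisen (Dieckmann-type) acylation, the closest known reactions being lateral lithiation of 5-alkylisoxazoles bearing a 4-carbonyl group followed by acylation with esters. Ring B closes in a 6-(enolendo)-exo-trig mode and comprises the lateral carbon, isoxazole C5 and C4, the ketone carbon, the CMe2 carbon and the former ester carbon. The only new stereocentre, C7, forms racemic and is deprotonated at once because it lies between the new ketone and the isoxazole, so no control is needed; this enolate formation drives the condensation and shields both ring ketones from retro-Claisen attack by lithium methoxide. The step needs site selectivity for the lateral CH2 over the 3-methyl group and the butanoyl α-CH2: only the C5 side chain is conjugated with the 4-acyl group, and the butanoyl enolate that the excess base also forms could reach the ester only through a macrocyclic transition state, so it should remain a spectator (high dilution suppresses intermolecular condensation). The ester carbon bears no α-hydrogen, so it cannot be lost to enolisation.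

**Step 10**
Reactants: 17 the benzisoxazoledione
Product: 18 2-(1-aminoethylidene)-6-[(3-butanoyl-2,4-dihydroxy-6-methoxy-5-methylphenyl)methyl]-5-hydroxy-4,4-dimethylcyclohex-5-ene-1,3-dione
Conditions: H2 (1 atm), 10% Pd/C, EtOAc–MeOH, rt
Reagents that add atoms: none
Why: Catalytic hydrogenolysis should cleave both O-benzyl bonds and the weak N–O bond of the 4-acylisoxazole, unmasking the acetyl-dione as its enaminone (vinylogous amide), while the chelated aryl ketone and the enolised trione are not reduced under these conditions.

**Step 11**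
Reactants: 18 the enaminone
Product: 19 2-acetyl-6-[(3-butanoyl-2,4-dihydroxy-6-methoxy-5-methylphenyl)methyl]-3,5-dihydroxy-4,4-dimethylcyclohexa-2,5-dien-1-one (target, CNP0414731.0)
Conditions: 2 M HCl, THF, 50 °C
Reagents that add atoms: water, O
Why: Acid hydrolysis of the vinylogous amide, by protonation and addition of water at the amino-bearing carbon with loss of ammonia as NH4Cl, should give the acetyl triketone; because this amino-ethylidene-dione is chelated by two carbonyls and more robust than a simple enaminone, warm 2 M acid is specified.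

**Compound list**

1 | 2-methylphloroglucinol | Cc1c(O)cc(O)cc1O | starting material
2 | butanoyl chloride | CCCC(Cl)=O | starting material
3 | 1-(2,4,6-trihydroxy-3-methylphenyl)butan-1-one | CCCC(=O)c1c(O)cc(O)c(C)c1O | intermediate
4 | 1-(2,6-dihydroxy-4-methoxy-3-methylphenyl)butan-1-one (aspidinol) | CCCC(=O)c1c(O)cc(OC)c(C)c1O | intermediate
5 | 3-butanoyl-2,4-dihydroxy-6-methoxy-5-methylbenzaldehyde | CCCC(=O)c1c(O)c(C)c(OC)c(C=O)c1O | intermediate
6 | 2,4-bis(benzyloxy)-3-butanoyl-6-methoxy-5-methylbenzaldehyde | CCCC(=O)c1c(OCc2ccccc2)c(C)c(OC)c(C=O)c1OCc1ccccc1 | intermediate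
7 | ethyl 3,5-dimethylisoxazole-4-carboxylate | CCOC(=O)c1c(C)noc1C | starting material
8 | ethyl 5-(lithiomethyl)-3-methylisoxazole-4-carboxylate (not isolated) | CCOC(=O)c1c(C)noc1C[Li] | intermediate
9 | lithium alkoxide of (±)-ethyl 5-[2-[2,4-bis(benzyloxy)-3-butanoyl-6-methoxy-5-methylphenyl]-2-hydroxyethyl]-3-methylisoxazole-4-carboxylate (not isolated) | CCCC(=O)c1c(OCc2ccccc2)c(C)c(OC)c(C([O-])Cc2onc(C)c2C(=O)OCC)c1OCc1ccccc1.[Li+] | intermediate
10 | (±)-6-[2,4-bis(benzyloxy)-3-butanoyl-6-methoxy-5-methylphenyl]-3-methyl-6,7-dihydro-4H-pyrano[3,4-d]isoxazol-4-one (δ-lactone between the benzylic oxygen and the isoxazole 4-carboxyl) | CCCC(=O)c1c(OCc2ccccc2)c(C)c(OC)c(C2Cc3onc(C)c3C(=O)O2)c1OCc1ccccc1 | intermediate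
11 | 5-[2-[2,4-bis(benzyloxy)-3-butanoyl-6-methoxy-5-methylphenyl]ethyl]-3-methylisoxazole-4-carboxylic acid | CCCC(=O)c1c(OCc2ccccc2)c(C)c(OC)c(CCc2onc(C)c2C(=O)O)c1OCc1ccccc1 | intermediate
12 | 5-[2-[2,4-bis(benzyloxy)-3-butanoyl-6-methoxy-5-methylphenyl]ethyl]-3-methylisoxazole-4-carbonyl chloride | CCCC(=O)c1c(OCc2ccccc2)c(C)c(OC)c(CCc2onc(C)c2C(Cl)=O)c1OCc1ccccc1 | intermediate
13 | methyl isobutyrate (methyl 2-methylpropanoate) | COC(=O)C(C)C | starting material
14 | lithium 1-methoxy-2-methylprop-1-en-1-olate (not isolated) | [Li]OC(OC)=C(C)C | intermediate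
15 | methyl 3-[5-[2-[2,4-bis(benzyloxy)-3-butanoyl-6-methoxy-5-methylphenyl]ethyl]-3-methylisoxazol-4-yl]-2,2-dimethyl-3-oxopropanoate | CCCC(=O)c1c(OCc2ccccc2)c(C)c(OC)c(CCc2onc(C)c2C(=O)C(C)(C)C(=O)OC)c1OCc1ccccc1 | intermediate
16 | lateral lithio anion of 15, metalated at the CH2 on isoxazole C5 (drawn as the mono-anion; the butanoyl group may also be enolised by the excess base; not isolated) | CCCC(=O)c1c(OCc2ccccc2)c(C)c(OC)c(C[CH-]c2onc(C)c2C(=O)C(C)(C)C(=O)OC)c1OCc1ccccc1.[Li+] | intermediate
17 | (±)-7-[[2,4-bis(benzyloxy)-3-butanoyl-6-methoxy-5-methylphenyl]methyl]-3,5,5-trimethyl-1,2-benzoxazole-4,6(5H,7H)-dione (enolisable at C7) | CCCC(=O)c1c(OCc2ccccc2)c(C)c(OC)c(CC2C(=O)C(C)(C)C(=O)c3c(C)noc23)c1OCc1ccccc1 | intermediate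
18 | 2-(1-aminoethylidene)-6-[(3-butanoyl-2,4-dihydroxy-6-methoxy-5-methylphenyl)methyl]-5-hydroxy-4,4-dimethylcyclohex-5-ene-1,3-dione | CCCC(=O)c1c(O)c(C)c(OC)c(CC2=C(O)C(C)(C)C(=O)C(=C(C)N)C2=O)c1O | intermediate
19 | 2-acetyl-6-[(3-butanoyl-2,4-dihydroxy-6-methoxy-5-methylphenyl)methyl]-3,5-dihydroxy-4,4-dimethylcyclohexa-2,5-dien-1-one | CCCC(=O)c1c(O)c(C)c(OC)c(CC2=C(O)C(C)(C)C(O)=C(C(C)=O)C2=O)c1O | target

**Step count and risk**

Total steps: 11. Longest linear sequence: 11 steps (1 → 19; 7 and 13 enter as purchased materials).

Steps most likely to fail: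

1. Step 9 (key step). Ring closure may be slow because a hindered secondary carbanion must attack a neopentyl-type ester, so that methoxide-induced retro-Claisen cleavage of the non-enolisable β-keto ester, or intermolecular condensation through the butanoyl enolate, overtakes cyclisation. Fallback, setting out from 7, 13 and 6 and returning at 17: the same ring is closed on the unhindered methyl compound and the benzyl group is attached afterwards. Ester 7 would be saponified (NaOH, aqueous EtOH) to 3,5-dimethylisoxazole-4-carboxylic acid F1 and converted with oxalyl chloride into 3,5-dimethylisoxazole-4-carbonyl chloride F2. F2 would acylate enolate 14 (from 13 and LDA) to give methyl 3-(3,5-dimethylisoxazol-4-yl)-2,2-dimethyl-3-oxopropanoate F3. LDA (2.2 equiv, THF, −78 → 0 °C) would close F3 through a primary lateral anion, with no competing ketone, to 3,5,5-trimethyl-1,2-benzoxazole-4,6(5H,7H)-dione F4. Reductive Knoevenagel alkylation of F4 at C7 with aldehyde 6 (L-proline cat., Hantzsch ester, EtOH, rt) would pass through the 7-arylidene compound F5 (not isolated), which the dihydropyridine reduces in situ to 17.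

2. Step 11. Hydrolysis of the doubly chelated vinylogous amide may stall under conditions mild enough for the product, and forcing it in acid may cause cyclodehydration between a ring A phenol and a ring B carbonyl or scrambling of the methylene bridge. Fallback, setting out from 17 and returning at 19: the hydrolysis is done while ring A is still benzylated and the hydrogenolysis is moved to the end. Mo(CO)6 in MeCN–H2O at 80 °C would cleave only the N–O bond to give the bis-benzyl enaminone 2-(1-aminoethylidene)-6-[[2,4-bis(benzyloxy)-3-butanoyl-6-methoxy-5-methylphenyl]methyl]-5-hydroxy-4,4-dimethylcyclohex-5-ene-1,3-dione F6. Aqueous NaOH in EtOH at 60 °C, then acidification, would hydrolyse F6 to the bis-benzyl triketone 2-acetyl-6-[[2,4-bis(benzyloxy)-3-butanoyl-6-methoxy-5-methylphenyl]methyl]-3,5-dihydroxy-4,4-dimethylcyclohexa-2,5-dien-1-one F7; the benzylated ring A can form neither a quinone methide nor a xanthene. Neutral hydrogenolysis (H2, Pd/C, EtOAc) would then give 19.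

3. Step 5. Addition to the deactivated, di-ortho-substituted aldehyde may be reversible or slow, proton transfer from the butanoyl ketone may quench the lateral anion, and lactonisation may be incomplete. Fallback, setting out from 7 and 6 and returning at 11 (steps 5 and 6 are both bypassed): an olefination–reduction sequence. Radical bromination of 7 (NBS, dibenzoyl peroxide cat., PhCF3, reflux) would give ethyl 5-(bromomethyl)-3-methylisoxazole-4-carboxylate F8. Arbuzov reaction with P(OEt)3 at 120 °C would give ethyl 5-[(diethoxyphosphoryl)methyl]-3-methylisoxazole-4-carboxylate F9. Horner–Wadsworth–Emmons olefination of 6 (NaH, THF, 0 °C → rt) would give ethyl 5-[(E)-2-[2,4-bis(benzyloxy)-3-butanoyl-6-methoxy-5-methylphenyl]ethenyl]-3-methylisoxazole-4-carboxylate F10. Diimide reduction (TsNHNH2, NaOAc, THF–H2O, reflux), which spares benzyl ethers, ketone and the N–O bond, would give ethyl 5-[2-[2,4-bis(benzyloxy)-3-butanoyl-6-methoxy-5-methylphenyl]ethyl]-3-methylisoxazole-4-carboxylate F11. Saponification (LiOH, THF–MeOH–H2O) would deliver 11.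

**Further compounds**

F1 | step 9 | 3,5-dimethylisoxazole-4-carboxylic acid | Cc1noc(C)c1C(=O)O
F2 | step 9 | 3,5-dimethylisoxazole-4-carbonyl chloride | Cc1noc(C)c1C(Cl)=O
F3 | step 9 | methyl 3-(3,5-dimethylisoxazol-4-yl)-2,2-dimethyl-3-oxopropanoate | COC(=O)C(C)(C)C(=O)c1c(C)noc1C
F4 | step 9 | 3,5,5-trimethyl-1,2-benzoxazole-4,6(5H,7H)-dione | Cc1noc2CC(=O)C(C)(C)C(=O)c12
F5 | step 9 | 7-[[2,4-bis(benzyloxy)-3-butanoyl-6-methoxy-5-methylphenyl]methylidene]-3,5,5-trimethyl-1,2-benzoxazole-4,6(5H,7H)-dione (alkene geometry not defined, not isolated) | CCCC(=O)c1c(OCc2ccccc2)c(C)c(OC)c(C=C2C(=O)C(C)(C)C(=O)c3c(C)noc23)c1OCc1ccccc1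
F6 | step 11 | 2-(1-aminoethylidene)-6-[[2,4-bis(benzyloxy)-3-butanoyl-6-methoxy-5-methylphenyl]methyl]-5-hydroxy-4,4-dimethylcyclohex-5-ene-1,3-dione | CCCC(=O)c1c(OCc2ccccc2)c(C)c(OC)c(CC2=C(O)C(C)(C)C(=O)C(=C(C)N)C2=O)c1OCc1ccccc1
F7 | step 11 | 2-acetyl-6-[[2,4-bis(benzyloxy)-3-butanoyl-6-methoxy-5-methylphenyl]methyl]-3,5-dihydroxy-4,4-dimethylcyclohexa-2,5-dien-1-one | CCCC(=O)c1c(OCc2ccccc2)c(C)c(OC)c(CC2=C(O)C(C)(C)C(O)=C(C(C)=O)C2=O)c1OCc1ccccc1
F8 | step 5 | ethyl 5-(bromomethyl)-3-methylisoxazole-4-carboxylate | CCOC(=O)c1c(C)noc1CBr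
F9 | step 5 | ethyl 5-[(diethoxyphosphoryl)methyl]-3-methylisoxazole-4-carboxylate | CCOC(=O)c1c(C)noc1CP(=O)(OCC)OCC
F10 | step 5 | ethyl 5-[(E)-2-[2,4-bis(benzyloxy)-3-butanoyl-6-methoxy-5-methylphenyl]ethenyl]-3-methylisoxazole-4-carboxylate | CCCC(=O)c1c(OCc2ccccc2)c(C)c(OC)c(/C=C/c2onc(C)c2C(=O)OCC)c1OCc1ccccc1
F11 | step 5 | ethyl 5-[2-[2,4-bis(benzyloxy)-3-butanoyl-6-methoxy-5-methylphenyl]ethyl]-3-methylisoxazole-4-carboxylate | CCCC(=O)c1c(OCc2ccccc2)c(C)c(OC)c(CCc2onc(C)c2C(=O)OCC)c1OCc1ccccc1
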